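**Retrosynthetic overview**
1. The epoxide is the last ring formed. The target comes from PPh3-induced SN2′ deoxygenation of the C2–C5 endoperoxide, which comes from a singlet-oxygen [4+2] on the ring diene, both in one pot.
2. The side chain comes from a syn boron aldol of pentan-3-one with the 2-(cyclohexadienyl)acrolein. The chiral boron reagent sets both side-chain centres and converts the racemic ring into two separable diastereomers.
3. The cyclohexadiene is the second ring. It forms by thermal disrotatory 6π electrocyclisation of an (E,Z,E)-triene, which is made and cyclised in one operation by hydrozirconation/Negishi coupling of an enynol with a (Z)-dienyl iodide.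
4. The pyranone is the first ring. It forms by polyketide-style Claisen chain extension to a 3,5-diketo ester, then lactonisation and O-methylation.
5. Ring order is pyranone, cyclohexadiene, epoxide. Ring locants below: C1 carries the side chain, C2/C4/C6 carry methyl groups, and C6 also carries the pyranone.

Assumption: the electrocyclisation gives a racemate (SMILES of 19 and 20 show the enantiomer carried on), and (+)-Ipc2BOTf, made from (−)-α-pinene, is taken as the reagent enantiomer that attacks the re face of the aldehyde.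

**Step 1**
Reactants: 1 prop-2-yn-1-ol (propargyl alcohol)
Product: 3 (Z)-3-iodo-2-methylprop-2-en-1-ol, via vinylmagnesium alkoxide 2 (not isolated)
Conditions: MeMgBr (2.5 equiv), CuI (10 mol %), THF, −10 °C to rt; I2, −10 °C to rt; aq Na2S2O3
Reagents that add atoms: methylmagnesium bromide C[Mg]Br; iodine II
Why: Copper-catalysed anti-carbomagnesiation of the propargylic magnesium alkoxide puts Me on the internal carbon and Mg cis to CH2O in a chelate, so iodinolysis with retention gives only the (Z)-iodide that later becomes the central Z-alkene of the triene.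

**Step 2**
Reactants: 3 (Z)-3-iodo-2-methylprop-2-en-1-ol; 4 ethyl 2-(triphenylphosphoranylidene)propanoate
Product: 6 ethyl (2E,4Z)-5-iodo-2,4-dimethylpenta-2,4-dienoate, via (Z)-3-iodo-2-methylprop-2-enal 5 (not isolated)
Conditions: MnO2 (15 equiv), 4 (1.3 equiv), CH2Cl2, rt, dark
Reagents that add atoms: none
Why: Tandem MnO2 oxidation/Wittig olefination traps the isomerisation-prone (Z)-iodoenal as it forms, and the stabilised α-methyl ylide gives the (E)-trisubstituted enoate.

**Step 3**
Reactants: 6 ethyl (2E,4Z)-5-iodo-2,4-dimethylpenta-2,4-dienoate; 7 methyl 2-methyl-3-oxopentanoate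
Product: 10 4-hydroxy-6-[(2E,4Z)-5-iodo-4-methylpenta-2,4-dien-2-yl]-3,5-dimethyl-2H-pyran-2-one, via dilithio dianion 8 (not isolated), via diketo ester 9 (not isolated)
Conditions: 7 (2.2 equiv), LDA (4.4 equiv), THF, −78 to 0 °C; 6, 0 °C to rt; 1 M HCl; crude 9, DBU, PhMe, 60 °C
Reagents that add atoms: none
Why: γ-Acylation of a β-keto ester dianion by an ester (Claisen condensation of the Huckin–Weiler type) copies polyketide chain extension, and DBU then closes the enolised C5 oxygen onto the methyl ester (lactonisation) to give the 4-hydroxy-2-pyranone, in which no sp3 stereocentre survives.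

**Step 4**
Reactants: 10 4-hydroxy-6-[(2E,4Z)-5-iodo-4-methylpenta-2,4-dien-2-yl]-3,5-dimethyl-2H-pyran-2-one
Product: 12 2-[(2E,4Z)-5-iodo-4-methylpenta-2,4-dien-2-yl]-6-methoxy-3,5-dimethyl-4H-pyran-4-one, via hydroxypyrylium triflate 11 (not isolated)
Conditions: MeOTf (2 equiv), CH2Cl2, rt; sat. aq NaHCO3
Reagents that add atoms: methyl triflate COS(=O)(=O)C(F)(F)F
Why: In this regioselective O-methylation the hard methylating agent alkylates the most basic site, the lactone carbonyl oxygen, and the resulting 4-hydroxy-2-methoxypyrylium ion loses its proton on bicarbonate work-up to give the 2-methoxy-4-pyranone rather than the 4-methoxy-2-pyranone.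

**Step 5**
Reactants: 13 2-bromoprop-2-en-1-ol; 14 propyne
Product: 15 2-methylidenepent-3-yn-1-ol
Conditions: PdCl2(PPh3)2 (2 mol %), CuI (4 mol %), Et3N, THF, 14 (2 equiv), rt to 45 °C, sealed tube
Reagents that add atoms: none
Why: Sonogashira coupling of a vinyl bromide with a terminal alkyne tolerates the free alcohol and creates no stereo element.

**Step 6**
Reactants: 15 2-methylidenepent-3-yn-1-ol; 12 2-[(2E,4Z)-5-iodo-4-methylpenta-2,4-dien-2-yl]-6-methoxy-3,5-dimethyl-4H-pyran-4-one
Product: 19 rac-2-[(1R,6R)-6-(6-methoxy-3,5-dimethyl-4-oxo-4H-pyran-2-yl)-2,4,6-trimethylcyclohexa-2,4-dien-1-yl]prop-2-en-1-ol (pyranone cis to side chain), via alkenylzirconocene 16 (not isolated), via alkenylzinc chloride 17 (not isolated), via (E,Z,E)-tetraenol 18 (not isolated)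
Conditions: Cp2Zr(H)Cl (2.2 equiv), THF, 0 to 40 °C, dark; ZnCl2 (1.1 equiv), 0 °C; 12 (0.85 equiv), Pd(PPh3)4 (5 mol %), rt; cold 0.5 M HCl work-up; crude 18, PhMe, BHT, 80 °C, argon
Reagents that add atoms: none
Why: After the first equivalent caps the OH, syn hydrozirconation of the Me–C≡C unit equilibrates to Zr on the less hindered methyl-bearing carbon, Zr-to-Zn transmetalation and Negishi coupling keep the geometry of both alkenyl partners to give the (E,Z,E)-triene, and its thermal disrotatory 6π electrocyclisation turns the two outward groups (pyranone on C6, side chain on C1) to the same face, which sets the cis C1/C6 relationship in racemic form.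

**Step 7**
Reactants: 19 rac-2-[(1R,6R)-6-(6-methoxy-3,5-dimethyl-4-oxo-4H-pyran-2-yl)-2,4,6-trimethylcyclohexa-2,4-dien-1-yl]prop-2-en-1-ol
Product: 20 rac-2-[(1S,6R)-6-(6-methoxy-3,5-dimethyl-4-oxo-4H-pyran-2-yl)-2,4,6-trimethylcyclohexa-2,4-dien-1-yl]prop-2-enal (same spatial arrangement as 19; the C1 descriptor changes by priority only)
Conditions: MnO2 (20 equiv), CH2Cl2, rt; product kept at or below rt
Reagents that add atoms: none
Why: Allylic alcohol oxidation by MnO2 touches only the primary allylic carbinol, and the diene cannot aromatise because C6 is quaternary, so no stereocentre is affected.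

**Step 8**
Reactants: 20 rac-2-[(1S,6R)-6-(6-methoxy-3,5-dimethyl-4-oxo-4H-pyran-2-yl)-2,4,6-trimethylcyclohexa-2,4-dien-1-yl]prop-2-enal; 21 pentan-3-one
Product: 24 (4R,5R)-5-hydroxy-6-[(1R,6R)-6-(6-methoxy-3,5-dimethyl-4-oxo-4H-pyran-2-yl)-2,4,6-trimethylcyclohexa-2,4-dien-1-yl]-4-methylhept-6-en-3-one, via (Z)-enol borinate 22 (not isolated), via boron aldolate 23 (not isolated)
Conditions: 21 (3 equiv), (+)-Ipc2BOTf (2 equiv, stock solution in hexane), iPr2NEt, CH2Cl2, −78 °C; 20, −78 to −20 °C; MeOH, pH 7 buffer, 30 % H2O2, 0 °C; SiO2 separation of the two diastereomers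
Reagents that add atoms: none
Why: In this Paterson-type boron aldol the (Z)-enol borinate reacts through a chair Zimmerman–Traxler transition state to give the syn aldol, the Ipc ligands direct attack to the re face of the aldehyde to set (4R,5R) (about 90 % ee by analogy with methacrolein), and because the remote ring centres hardly bias the aldehyde both ring enantiomers react, so chromatographic removal of the (1S,6S) diastereomer fixes the absolute configuration at C1 and C6.

**Step 9**
Reactants: 24 (4R,5R)-5-hydroxy-6-[(1R,6R)-6-(6-methoxy-3,5-dimethyl-4-oxo-4H-pyran-2-yl)-2,4,6-trimethylcyclohexa-2,4-dien-1-yl]-4-methylhept-6-en-3-one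
Product: 26 CNP0233636.2 = (4R,5R)-5-hydroxy-6-[(1S,2R,3R,6R)-3-(6-methoxy-3,5-dimethyl-4-oxo-4H-pyran-2-yl)-1,3,5-trimethyl-7-oxabicyclo[4.1.0]hept-4-en-2-yl]-4-methylhept-6-en-3-one, via endoperoxide 25 (not isolated)
Conditions: O2, tetraphenylporphyrin (1 mol %), dry CH2Cl2, white LED, −40 °C; argon purge; PPh3 (1.1 equiv), −40 °C to rt; Et3N-deactivated SiO2
Reagents that add atoms: dioxygen O=O
Why: Singlet-oxygen [4+2] cycloaddition takes the diene face that carries only C6-CH3 and C1-H (anti to pyranone and side chain) while the 1,1-disubstituted alkene is inert to 1O2, and PPh3 then attacks the less hindered peroxide oxygen (on C5, bridgehead H instead of bridgehead CH3), so the retained C2 alkoxide closes on C3 in a syn SN2′ expulsion of Ph3PO (the known phosphine deoxygenation of 2,3-dioxabicyclo[2.2.2]octenes to diene monoepoxides), which sets ring C2 (S) and C3 (R) and leaves the alkene at C4=C5.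

**Compound list**
1 | prop-2-yn-1-ol | C#CCO | starting material
2 | (Z)-vinylmagnesium bromide/magnesium alkoxide from anti-carbomagnesiation | Br[Mg]/C=C(/C)CO[Mg]Br | intermediate
3 | (Z)-3-iodo-2-methylprop-2-en-1-ol | I/C=C(/C)CO | intermediate
4 | ethyl 2-(triphenylphosphoranylidene)propanoate | CCOC(=O)C(C)=P(c1ccccc1)(c1ccccc1)c1ccccc1 | starting material
5 | (Z)-3-iodo-2-methylprop-2-enal | I/C=C(/C)C=O | intermediate
6 | ethyl (2E,4Z)-5-iodo-2,4-dimethylpenta-2,4-dienoate | I/C=C(/C)\C=C(/C)C(=O)OCC | intermediate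
7 | methyl 2-methyl-3-oxopentanoate | CCC(=O)C(C)C(=O)OC | starting material
8 | dilithio dianion of 7 | CC=C(O[Li])C(C)=C(OC)O[Li] | intermediate
9 | methyl (6E,8Z)-9-iodo-2,4,6,8-tetramethyl-3,5-dioxonona-6,8-dienoate (C2/C4 epimers and enols) | I/C=C(/C)\C=C(/C)C(=O)C(C)C(=O)C(C)C(=O)OC | intermediate
10 | 4-hydroxy-6-[(2E,4Z)-5-iodo-4-methylpenta-2,4-dien-2-yl]-3,5-dimethyl-2H-pyran-2-one | I/C=C(/C)\C=C(/C)c1oc(=O)c(C)c(O)c1C | intermediate
11 | 4-hydroxy-2-methoxypyrylium triflate of 10 | I/C=C(/C)\C=C(/C)c1[o+]c(OC)c(C)c(O)c1C.[O-]S(=O)(=O)C(F)(F)F | intermediate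
12 | 2-[(2E,4Z)-5-iodo-4-methylpenta-2,4-dien-2-yl]-6-methoxy-3,5-dimethyl-4H-pyran-4-one | I/C=C(/C)\C=C(/C)c1oc(OC)c(C)c(=O)c1C | intermediate
13 | 2-bromoprop-2-en-1-ol | C=C(Br)CO | starting material
14 | propyne | CC#C | starting material
15 | 2-methylidenepent-3-yn-1-ol | CC#CC(=C)CO | intermediate
16 | (E)-alkenyl-ZrCp2Cl at the methyl-bearing carbon, OH capped as O-ZrCp2Cl (Cp drawn η1) | C=C(CO[Zr](Cl)(C1C=CC=C1)C1C=CC=C1)/C=C(\C)/[Zr](Cl)(C1C=CC=C1)C1C=CC=C1 | intermediate
17 | corresponding (E)-alkenylzinc chloride | C=C(CO[Zr](Cl)(C1C=CC=C1)C1C=CC=C1)/C=C(\C)/[Zn]Cl | intermediate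
18 | 2-[(2E,4Z,6E)-9-hydroxy-4,6-dimethyl-8-methylidenenona-2,4,6-trien-2-yl]-6-methoxy-3,5-dimethyl-4H-pyran-4-one | C=C(CO)/C=C(\C)/C=C(/C)\C=C(/C)c1oc(OC)c(C)c(=O)c1C | intermediate
19 | rac-(1R,6R) cyclohexadienyl allylic alcohol, pyranone cis to side chain (enantiomer carried on is drawn) | C=C(CO)[C@H]1C(C)=CC(C)=C[C@@]1(C)c1oc(OC)c(C)c(=O)c1C | intermediate
20 | rac-(1S,6R) 2-(cyclohexadienyl)acrolein, same spatial arrangement (enantiomer carried on is drawn) | C=C(C=O)[C@H]1C(C)=CC(C)=C[C@@]1(C)c1oc(OC)c(C)c(=O)c1C | intermediate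
21 | pentan-3-one | CCC(=O)CC | starting material
22 | (Z)-pent-2-en-3-yl diisopinocampheylborinate, Ipc from (−)-α-pinene | C/C=C(/CC)OB([C@H]1C[C@H]2C[C@@H]([C@@H]1C)C2(C)C)[C@H]1C[C@H]2C[C@@H]([C@@H]1C)C2(C)C | intermediate
23 | O-B(Ipc)2 aldolate of 24 | C=C([C@H](OB([C@H]1C[C@H]2C[C@@H]([C@@H]1C)C2(C)C)[C@H]1C[C@H]2C[C@@H]([C@@H]1C)C2(C)C)[C@@H](C)C(=O)CC)[C@H]1C(C)=CC(C)=C[C@@]1(C)c1oc(OC)c(C)c(=O)c1C | intermediate
24 | (4R,5R)-5-hydroxy-6-[(1R,6R)-6-(6-methoxy-3,5-dimethyl-4-oxo-4H-pyran-2-yl)-2,4,6-trimethylcyclohexa-2,4-dien-1-yl]-4-methylhept-6-en-3-one | C=C([C@H](O)[C@@H](C)C(=O)CC)[C@H]1C(C)=CC(C)=C[C@@]1(C)c1oc(OC)c(C)c(=O)c1C | intermediate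
25 | C2–C5 endoperoxide of 24 (1,5,8-trimethyl-2,3-dioxabicyclo[2.2.2]oct-5-ene core, O–O bridge on the face of C1-H and C6-CH3) | C=C([C@H](O)[C@@H](C)C(=O)CC)[C@H]1[C@@]2(C)C=C(C)[C@H](OO2)[C@@]1(C)c1oc(OC)c(C)c(=O)c1C | intermediate
26 | CNP0233636.2 | C=C([C@H](O)[C@@H](C)C(=O)CC)[C@H]1[C@]2(C)O[C@@H]2C(C)=C[C@@]1(C)c1oc(OC)c(C)c(=O)c1C | target

**Step count**
- Total steps: 9.
- Longest linear sequence: 8 (steps 1, 2, 3, 4, 6, 7, 8, 9).

**Three steps most likely to fail**

Step 9 is the riskiest. If the phosphorus intermediate ionises at the tertiary allylic C2–O bond instead of reacting as the sterically chosen C5–O–P species, the C4–C5 epoxide isomer results. Side-chain OH guidance could also erode the facial selectivity of 1O2. The fallback drops the cycloaddition/deoxygenation logic and uses direct electrophilic oxygen transfer. It sets out from 24, which is treated with dimethyldioxirane (acetone/CH2Cl2, −78 to −40 °C) or NaHCO3-buffered mCPBA. It relies on C4=C5 being neopentyl-like next to quaternary C6 and on the 1,1-disubstituted alkene being the least nucleophilic, so that C2=C3 is epoxidised from the same open face. It comes back to the route at 26 and makes no new compound.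

Step 6 can fail through imperfect hydrozirconation regiochemistry, Z to E erosion at palladium, or a [1,7]-hydrogen shift competing with ring closure. The fallback reverses the polarity and uses two isolated, purified partners. It sets out from 12 and 15. Stannylation of 12 with Me3SnSnMe3 (Pd(PPh3)4, PhMe, 80 °C) gives the dienyl trimethylstannane F1. Hydrozirconation of 15 quenched with I2 gives (3E)-4-iodo-2-methylidenepent-3-en-1-ol F2, which is freed of any regioisomer by chromatography. A neutral Stille coupling of the unhindered CH–Sn terminus of F1 with F2 (Pd2(dba)3, AsPh3, CuI, NMP, rt) comes back to the route at 18, which is heated to 19 as before. This costs two extra steps.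

Step 3 may be sluggish because a secondary carbanion has to acylate on a hindered, conjugated α-methyl dienoate, and it may give conjugate addition. The fallback replaces the Claisen acylation by aldol addition followed by oxidation. It sets out from 3 and 7. MnO2 oxidation of 3 in the presence of 2-(triphenylphosphoranylidene)propanal gives (2E,4Z)-5-iodo-2,4-dimethylpenta-2,4-dienal F3. Dianion 8 adds to this aldehyde at −78 °C to give methyl (6E,8Z)-5-hydroxy-9-iodo-2,4,6,8-tetramethyl-3-oxonona-6,8-dienoate F4 as an inconsequential diastereomer mixture. Dess–Martin periodinane then comes back to the route at 9, which is cyclised with DBU to 10. This also costs two extra steps.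

**Further compounds**
F0 | step 9 | none | none
F1 | step 6 | 2-methoxy-3,5-dimethyl-6-[(2E,4Z)-4-methyl-5-(trimethylstannyl)penta-2,4-dien-2-yl]-4H-pyran-4-one | C[Sn](C)(C)/C=C(/C)\C=C(/C)c1oc(OC)c(C)c(=O)c1C
F2 | step 6 | (3E)-4-iodo-2-methylidenepent-3-en-1-ol | C=C(CO)/C=C(\C)/I
F3 | step 3 | (2E,4Z)-5-iodo-2,4-dimethylpenta-2,4-dienal | I/C=C(/C)\C=C(/C)C=O
F4 | step 3 | methyl (6E,8Z)-5-hydroxy-9-iodo-2,4,6,8-tetramethyl-3-oxonona-6,8-dienoate (diastereomer mixture) | I/C=C(/C)\C=C(/C)C(O)C(C)C(=O)C(C)C(=O)OC
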